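The synthesis rests on cutting the Z C1=C10 double bond, the only C=C of the ten-membered carbocycle. Ring-closing metathesis of an open-chain diene that already holds both oxiranes and both acetates closes this ring last and gives the target itself. The step exploits three features that together fold the chain. These are the in-ring cis geometry of C1=C10, which a ten-membered ring prefers, the cis-fused C4–C5 oxirane, and the fully substituted spiro carbon C7. The precursor ends in a but-3-enyl group (on C4) and an isopropenyl ketone (C9, C10). Its four stereocentres come from one double Sharpless epoxidation of a skipped diene diol made by two anti-carbomagnesiations.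

Key step: step 6

Remark on numbering: germacrane numbering is used for all compounds, open-chain ones included.
- C1=C10 is the ring alkene, and C14 is the methyl group on C10.
- C9 is the ketone carbon and C8 is a CH2 group.
- C7 is the spiro oxirane carbon and C6 is a CH2 group.
- C5 and C4 are the carbons of the fused oxirane, and C15 is the CH2O group on C4.
- C3 and C2 are CH2 groups.
- C11 is the exocyclic oxirane carbon, with C12 (CH2O) and C13 (CH3).

The target is 4R,5R,7S,11R. In 12 and 13 the descriptor at C7 reads R only because the CIP ranking of C6 and C8 is reversed there. The spatial arrangement is the same.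

Step 1
Reactants: 1 tert-butyldimethyl(prop-2-yn-1-yloxy)silane; 2 4-chlorobut-2-yn-1-ol
Product: 4 7-[(tert-butyldimethylsilyl)oxy]hepta-2,5-diyn-1-ol, via 4-iodobut-2-yn-1-ol 3 (not isolated)
Conditions: CuI, NaI, K2CO3, DMF, rt
Reagents that add atoms: none
Why: Copper-mediated propargylic substitution (skipped-diyne synthesis) in which the copper acetylide of 1 displaces the halide of 3, made from 2 by Finkelstein exchange, at the primary carbon, with the free hydroxyl group and the silyl ether tolerated and no stereocentre formed.

Step 2
Reactants: 4 7-[(tert-butyldimethylsilyl)oxy]hepta-2,5-diyn-1-ol; 5 but-3-en-1-ylmagnesium bromide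
Product: 8 (E)-2-(but-3-en-1-yl)hept-2-en-5-yne-1,7-diol, via magnesium chelate 6 (not isolated), via silyl ether 7 (not isolated)
Conditions: 5 (3 equiv), CuI (20 mol %), Et2O–THF, −20 °C to rt; then 2 M aq HCl, THF, rt
Reagents that add atoms: none
Why: Hydroxyl-directed, copper-catalysed anti-carbomagnesiation of a propargylic alcohol, in which only the alkyne next to the free alkoxide reacts, the butenyl group goes to C4 and magnesium to C5 in a five-membered chelate, so that protonation leaves H cis to C15 (E alkene, C3 cis to C6) and the acidic work-up then cleaves the primary silyl ether.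

Step 3
Reactants: 8 (E)-2-(but-3-en-1-yl)hept-2-en-5-yne-1,7-diol; 9 1-bromo-3-methylbut-2-ene (prenyl bromide)
Product: 11 (2E,5E)-6-(but-3-en-1-yl)-2-methyl-3-(3-methylbut-2-en-1-yl)hepta-2,5-diene-1,7-diol, via vinylmagnesium chelate 10 (not isolated)
Conditions: MeMgBr (5 equiv), CuI (0.5 equiv), Et2O–toluene, 0 to 40 °C; then 9 (excess), −20 °C to rt; aq NH4Cl
Reagents that add atoms: methylmagnesium bromide, C[Mg]Br
Why: The same directed anti-carbomagnesiation now puts methyl on C11 and magnesium on C7, held cis to the C12 alkoxide, and copper-assisted SN2 allylation of this vinylmagnesium by prenyl bromide with retention gives the tetrasubstituted alkene with C8 cis to C12 and C6 cis to C13.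

Step 4
Reactants: 11 (2E,5E)-6-(but-3-en-1-yl)-2-methyl-3-(3-methylbut-2-en-1-yl)hepta-2,5-diene-1,7-diol
Product: 12 bis-epoxy diol (4R,5R,7R,11R)
Conditions: Ti(OiPr)4, D-(−)-diethyl tartrate, t-BuOOH (decane), 4 Å molecular sieves, CH2Cl2, −25 °C
Reagents that add atoms: tert-butyl hydroperoxide, CC(C)(C)OO
Why: Double Sharpless asymmetric epoxidation, in which the D-(−)-tartrate catalyst attacks both allylic alcohols on the face that gives the 2R-type epoxy alcohol (C4 and C11), syn delivery turns the two alkene geometries into C5 and C7, the two alkenes without a hydroxyl group stay untouched, and the double reagent control turns the rare wrong-face events into separable diastereomers.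

Step 5
Reactants: 12 bis-epoxy diol (4R,5R,7R,11R)
Product: 16 open-chain bis-epoxy diacetate with isopropenyl ketone (4R,5R,7S,11R), via diacetate 13 (not isolated), via allylic hydroperoxide 14 (not isolated), via peracetate 15 (not isolated)
Conditions: Ac2O, pyridine, DMAP (cat.), CH2Cl2, 0 °C; then tetraphenylporphyrin (cat.), O2, visible light, 0 °C, same flask
Reagents that add atoms: acetic anhydride, CC(=O)OC(C)=O; dioxygen, O=O
Why: After acetylation of both alcohols, singlet oxygen reacts only with the trisubstituted C9=C10 alkene (Schenck ene reaction, terminal alkene inert), abstraction of a methyl hydrogen should be favoured over the C8 hydrogens next to quaternary C7, and the secondary hydroperoxide is acetylated and loses acetic acid (Kornblum–DeLaMare-type fragmentation) to give the isopropenyl ketone, which erases the transient C9 stereocentre.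

Step 6
Reactants: 16 open-chain bis-epoxy diacetate with isopropenyl ketone (4R,5R,7S,11R)
Product: 17 target, (1(10)Z,4R,5R,7S,11R)-12,15-diacetoxy-4,5:7,11-diepoxygermacr-1(10)-en-9-one
Conditions: second-generation Hoveyda–Grubbs catalyst (15 mol %), 1,4-benzoquinone (cat.), toluene (0.5 mM, slow addition of 16), 80 °C, argon sparge
Reagents that add atoms: none
Why: The ruthenium carbene loads on the monosubstituted alkene of the but-3-enyl arm, adds [2+2] to the isopropenyl C10=CH2 bond and cycloreverts, so that C1=C10 forms and ethene leaves (Chauvin mechanism; ring-closing metathesis of an enone–olefin diene, a known route to trisubstituted cyclic enones and to medium rings). The ten-membered carbocycle is closed end to end by this one C=C bond formation, and because 16 holds only these two terminal alkenes there is no exo/endo alternative and no smaller ring can compete. No stereocentre is made: C4, C5, C7 and C11 are spectators, and oxiranes, acetates and the ketone are inert to the catalyst. The only stereochemical issue is the alkene geometry, and since the metallacyclobutane leading to an in-ring trans C1=C10 is more strained in a ring that already holds the cis-fused oxirane, and cis-cyclodecenes are the more stable isomers, the Z enone should result. The selectivity needed is ring closure over oligomerisation, which is secured by high dilution, slow addition and removal of ethene, and in the substrate by the cis C4–C5 oxirane and the gem-disubstituted C7 (Thorpe–Ingold effect) acting as turn elements. The product alkene is trisubstituted and electron-poor, so it should not re-enter metathesis.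

Compound list
1 | tert-butyldimethyl(prop-2-yn-1-yloxy)silane | C#CCO[Si](C)(C)C(C)(C)C | starting material
2 | 4-chlorobut-2-yn-1-ol | OCC#CCCl | starting material
3 | 4-iodobut-2-yn-1-ol | OCC#CCI | intermediate
4 | 7-[(tert-butyldimethylsilyl)oxy]hepta-2,5-diyn-1-ol | OCC#CCC#CCO[Si](C)(C)C(C)(C)C | intermediate
5 | but-3-en-1-ylmagnesium bromide | C=CCC[Mg]Br | starting material
6 | magnesium chelate (five-membered C5–Mg–O–C15–C4 ring, butenyl on C4) | C=CCCC1=C(CC#CCO[Si](C)(C)C(C)(C)C)[Mg]OC1 | intermediate
7 | (E)-2-(but-3-en-1-yl)-7-[(tert-butyldimethylsilyl)oxy]hept-2-en-5-yn-1-ol | CC(C)(C)[Si](C)(C)OCC#CC/C=C(/CO)CCC=C | intermediate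
8 | (E)-2-(but-3-en-1-yl)hept-2-en-5-yne-1,7-diol | OCC#CC/C=C(/CO)CCC=C | intermediate
9 | 1-bromo-3-methylbut-2-ene (prenyl bromide) | CC(C)=CCBr | starting material
10 | vinylmagnesium chelate (five-membered C7–Mg–O–C12–C11 ring, methyl on C11, C15 as bromomagnesium alkoxide) | CC1=C(C/C=C(/CO[Mg]Br)CCC=C)[Mg]OC1 | intermediate
11 | (2E,5E)-6-(but-3-en-1-yl)-2-methyl-3-(3-methylbut-2-en-1-yl)hepta-2,5-diene-1,7-diol | OC/C(C)=C(\CC=C(C)C)C/C=C(/CO)CCC=C | intermediate
12 | [(2R,3R)-2-(but-3-en-1-yl)-3-{[(2R,3R)-3-(hydroxymethyl)-3-methyl-2-(3-methylbut-2-en-1-yl)oxiran-2-yl]methyl}oxiran-2-yl]methanol | OC[C@@]1(CCC=C)O[C@@H]1C[C@@]2(CC=C(C)C)O[C@]2(C)CO | intermediate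
13 | diacetate of 12 (4R,5R,7R,11R) | CC(=O)OC[C@@]1(CCC=C)O[C@@H]1C[C@@]2(CC=C(C)C)O[C@]2(C)COC(C)=O | intermediate
14 | C9 allylic hydroperoxide with C10 isopropenyl group (both C9 epimers; 4R,5R,7S,11R) | CC(=O)OC[C@@]1(CCC=C)O[C@@H]1C[C@@]2(CC(OO)C(C)=C)O[C@]2(C)COC(C)=O | intermediate
15 | C9 peracetate of 14 | CC(=O)OC[C@@]1(CCC=C)O[C@@H]1C[C@@]2(CC(OOC(C)=O)C(C)=C)O[C@]2(C)COC(C)=O | intermediate
16 | [(2R,3R)-3-{[(2S,3R)-3-(acetoxymethyl)-3-methyl-2-(3-methyl-2-oxobut-3-en-1-yl)oxiran-2-yl]methyl}-2-(but-3-en-1-yl)oxiran-2-yl]methyl acetate | CC(=O)OC[C@@]1(CCC=C)O[C@@H]1C[C@@]2(CC(=O)C(C)=C)O[C@]2(C)COC(C)=O | intermediate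
17 | (1(10)Z,4R,5R,7S,11R)-12,15-diacetoxy-4,5:7,11-diepoxygermacr-1(10)-en-9-one (CNP0185847.2) | CC(=O)OC[C@]12CC/C=C(/C)C(=O)C[C@]3(C[C@H]1O2)O[C@]3(C)COC(C)=O | target

Total step count: 6. Longest linear sequence: 6 steps (from 1 or 2 to 17).

Steps most likely to fail

Step 6 (ring-closing metathesis). The catalyst may not engage the electron-poor 1,1-disubstituted alkene, so that coupling of the but-3-enyl ends and oligomerisation take over. The fallback closes the ring at the carbinol oxidation level and restores the ketone afterwards. It sets out from 16. Luche reduction (NaBH4, CeCl3·7H2O, MeOH, −78 °C) gives the open-chain C9 allylic alcohol F1 as both epimers. Its alkene is no longer conjugated, and the free allylic hydroxyl group assists metathesis. Second-generation Grubbs catalyst at high dilution in CH2Cl2 should then close F1 to the ten-membered (Z)-C9 allylic alcohol F2. Dess–Martin periodinane buffered with NaHCO3 oxidises F2 to 17, where the fallback comes back to the route.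

Step 5 (acetylation, photooxygenation, dehydration). Singlet oxygen may also abstract a C8 hydrogen and place the hydroperoxide on C10. Once the C9 ketone exists, the pyridine/DMAP medium may also open the C7–C11 oxirane by β-elimination. The fallback replaces the ene reaction by a sequence with no regiochemical choice and no amine base. It sets out from 12. Acetylation alone gives 13, which is now isolated. OsO4 (cat.) with N-methylmorpholine N-oxide should dihydroxylate the trisubstituted alkene in preference to the terminal one and give the C9,C10 diol F3. Dess–Martin periodinane with NaHCO3 oxidises only the secondary hydroxyl group to give the C10-hydroxy C9 ketone F4. Burgess reagent (toluene, 50 °C) removes the tertiary hydroxyl group, which can eliminate only towards a methyl group. This gives 16, where the fallback comes back to the route.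

Step 3 (methylmagnesiation and prenylation). Three things may go wrong:
- Capture of the hindered vinylmagnesium may be slow.
- Attack may occur at the tertiary end of prenyl bromide (SN2′).
- The excess MeMgBr may consume the bromide.

The fallback separates the two bond formations and moves the C7–C8 bond to a palladium-catalysed cross-coupling. It sets out from 8. The chelate 10 is made as before but is quenched with I2, which gives the (Z)-C7 vinyl iodide F5 with retention. Stille coupling of F5 with tributyl(3-methylbut-2-en-1-yl)stannane (Pd2(dba)3, AsPh3, DMF, 50 °C), which tolerates the free hydroxyl groups and transfers the prenyl group through its primary carbon, gives 11. There the fallback comes back to the route.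

Further compounds
F1 | step 6 | open-chain C9 allylic alcohol (both C9 epimers) from 16 | CC(=O)OC[C@@]1(CCC=C)O[C@@H]1C[C@@]2(CC(O)C(C)=C)O[C@]2(C)COC(C)=O
F2 | step 6 | ten-membered (Z)-C9 allylic alcohol (9-hydroxy analogue of 17) | CC(=O)OC[C@]12CC/C=C(/C)C(O)C[C@]3(C[C@H]1O2)O[C@]3(C)COC(C)=O
F3 | step 5 | C9,C10 diol from 13 | CC(=O)OC[C@@]1(CCC=C)O[C@@H]1C[C@@]2(CC(O)C(C)(C)O)O[C@]2(C)COC(C)=O
F4 | step 5 | C10-hydroxy C9 ketone | CC(=O)OC[C@@]1(CCC=C)O[C@@H]1C[C@@]2(CC(=O)C(C)(C)O)O[C@]2(C)COC(C)=O
F5 | step 3 | (Z)-C7 vinyl iodide (iodine cis to C12) | OC/C(C)=C(\I)C/C=C(/CO)CCC=C
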